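**Retrosynthetic overview** (ring atoms O1–C6, side chain C1'–C15'; target = (6S)-6-[(2S,4S,6R)-2,4,6-trihydroxypentadecyl]-5,6-dihydro-2H-pyran-2-one)
1. The target comes from its 6'-O-TBS ether, and the C4' carbinol from a C4' ketone by chelate-directed syn reduction from the free C2' hydroxyl.
2. The dihydropyranone, the only ring of the target, is closed late (step 8) by lactonisation of a (Z)-5-hydroxy-2-enoate, made by opening a terminal oxirane (future C6/C5) with the ethyl propiolate anion and semi-hydrogenating.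
3. Key disconnection C4'–C5' (with C3'–C4' in the same flask): C4', as C2 of a 2-silyl-1,3-dithiane, opens (R)-2-nonyloxirane at C5'; the silyl group shifts from C to O; the regenerated C4' anion opens (R,R)-diepoxypentane at C3'.
4. Enabling feature: C4' is a carbinol carbon flanked on both sides by CH2–CH(O) units (C5'–C6' and C3'–C2'), the middle of a 1,3,5-triol, so it can be a masked acyl dianion between two terminal oxirane rings; C2' and ring C6 are 1,3-anti and so both come from one C2-symmetric bis-oxirane.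
5. Ring order: oxiranes of 3 and 6 (steps 2 and 4, opened in steps 5 and 6); 1,3-dithiane as a temporary ring (carried from 7, removed in step 7); dihydropyranone last (step 8).

Key step: step 5

Assumption: 1,5-dichloropentane-2,4-dione (4) is treated as a purchasable compound.

**Step 1**
Reactants: 1 (R)-epichlorohydrin
Product: 2 (2R)-1-chloroundecan-2-ol
Conditions: n-C8H17MgBr, CuI (5 mol %), THF, −40 → 0 °C
Reagents that add atoms: n-octylmagnesium bromide, CCCCCCCC[Mg]Br
Why: Copper-catalysed Grignard opening of the oxirane at its unsubstituted carbon (SN2) does not touch the C–O stereocentre of 1, so the (R)-chlorohydrin should result.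

**Step 2**
Reactants: 2 (2R)-1-chloroundecan-2-ol
Product: 3 (2R)-2-nonyloxirane
Conditions: NaOH (powdered), Et2O, rt
Reagents that add atoms: none
Why: Intramolecular Williamson displacement of chloride by the alkoxide closes the oxirane without involving the carbinol carbon, so the configuration is retained.

**Step 3**
Reactants: 4 1,5-dichloropentane-2,4-dione
Product: 5 (2R,4R)-1,5-dichloropentane-2,4-diol
Conditions: H2 (80 atm), [RuCl2((S)-BINAP)]2·NEt3 (0.1 mol %), MeOH, 80 °C; recrystallisation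
Reagents that add atoms: none
Why: Noyori asymmetric hydrogenation of a 1,3-diketone sets both carbinol centres by catalyst control ((S)-BINAP, chelation by the second carbonyl), and crystallisation should upgrade the C2-symmetric anti diol.

**Step 4**
Reactants: 5 (2R,4R)-1,5-dichloropentane-2,4-diol
Product: 6 (2R,2'R)-2,2'-methylenebis(oxirane)
Conditions: KOH (powdered), Et2O, rt
Reagents that add atoms: none
Why: Double intramolecular Williamson etherification of the bis-chlorohydrin closes both oxiranes without touching either stereocentre.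

**Step 5**
Reactants: 7 2-(tert-butyldimethylsilyl)-1,3-dithiane; 3 (2R)-2-nonyloxirane; 6 (2R,2'R)-2,2'-methylenebis(oxirane)
Product: 12 2-[(2R)-2-(tert-butyldimethylsilyloxy)undecyl]-2-{(2R)-3-[(2R)-oxiran-2-yl]-2-(triethylsilyloxy)propyl}-1,3-dithiane, via lithiated silyl dithiane 8 (not isolated), via lithium alkoxide adduct 9 (not isolated), via Brook-rearranged dithianyl anion 10 (not isolated), via epoxy lithium alkoxide 11 (not isolated)
Conditions: t-BuLi, Et2O, −78 → −45 °C; 3, Et2O, −78 → −25 °C; 6 (3 equiv), THF/HMPA, −78 → 0 °C; TESCl, −20 → 0 °C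
Reagents that add atoms: chlorotriethylsilane (TESCl), CC[Si](Cl)(CC)CC
Why: Deprotonation of 7 gives carbanion 8, which opens 3 by SN2 attack at its CH2 to form the C4'–C5' bond and alkoxide 9; in Et2O the silyl group stays on carbon, and only when HMPA is added does the 1,4-Brook rearrangement (C to O silyl shift) turn 9 into the new dithianyl anion 10, which opens one oxirane of 6 at its CH2 to give 11, silylated in the flask by TESCl. The closest known reaction type is the solvent-controlled one-flask three-component linchpin coupling of 2-silyl-1,3-dithianes with two different terminal epoxides (anion relay chemistry), extended here only by an O-silylating quench. No ring is closed: two oxiranes are opened and the 1,3-dithiane ring is carried through as the masked C4' ketone. No new stereocentre is created; the three stereocentres of 12 are those of 3 and 6, retained because attack occurs only at the CH2 termini. The step needs the right order of alkylation, mono-opening of 6 and site-selective silylation: the first is secured by the HMPA-gated timing of the silyl shift, the second by an excess of the volatile bis-oxirane, and the third by the migration itself, which puts TBS on the undecyl oxygen and leaves the other oxygen to take TES.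

**Step 6**
Reactants: 12 2-[(2R)-2-(tert-butyldimethylsilyloxy)undecyl]-2-{(2R)-3-[(2R)-oxiran-2-yl]-2-(triethylsilyloxy)propyl}-1,3-dithiane; 13 ethyl propiolate
Product: 15 ethyl (5S,7R)-8-{2-[(2R)-2-(tert-butyldimethylsilyloxy)undecyl]-1,3-dithian-2-yl}-5-hydroxy-7-(triethylsilyloxy)oct-2-ynoate, via ethyl 3-lithioprop-2-ynoate 14 (not isolated)
Conditions: 13, n-BuLi, THF, −78 °C; BF3·OEt2, then 12, −78 °C
Reagents that add atoms: none
Why: Yamaguchi-type alkynylation, in which acetylide 14 opens the BF3-activated terminal oxirane at its CH2 (SN2), so the oxirane carbinol centre is retained as the C5 hydroxyl of the ynoate.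

**Step 7**
Reactants: 15 ethyl (5S,7R)-8-{2-[(2R)-2-(tert-butyldimethylsilyloxy)undecyl]-1,3-dithian-2-yl}-5-hydroxy-7-(triethylsilyloxy)oct-2-ynoate
Product: 16 ethyl (5S,7R,11R)-11-(tert-butyldimethylsilyloxy)-5-hydroxy-9-oxo-7-(triethylsilyloxy)icos-2-ynoate
Conditions: MeI, CaCO3, MeCN/H2O (9:1), 45 °C
Reagents that add atoms: water, O
Why: Alkylative hydrolysis of the 1,3-dithiane (Corey–Seebach unmasking by S-methylation and hydrolysis, buffered by CaCO3) is near neutral, so both silyl ethers and the ynoate should survive, and no stereocentre is involved.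

**Step 8**
Reactants: 16 ethyl (5S,7R,11R)-11-(tert-butyldimethylsilyloxy)-5-hydroxy-9-oxo-7-(triethylsilyloxy)icos-2-ynoate
Product: 19 (6S)-6-[(2R,6R)-6-(tert-butyldimethylsilyloxy)-2-hydroxy-4-oxopentadecyl]-5,6-dihydro-2H-pyran-2-one, via Z-hydroxy enoate 17 (not isolated), via triethylsilyl-protected keto lactone 18 (not isolated)
Conditions: H2 (1 atm), Pd/CaCO3 poisoned with Pb(OAc)2 (Lindlar catalyst), quinoline, EtOAc, rt; filter; TsOH·H2O (0.2 equiv), THF/H2O (10:1), rt
Reagents that add atoms: none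
Why: Lindlar semi-hydrogenation gives the (Z)-enoate 17, whose 5-hydroxyl is the only one placed for six-membered ring closure and should lactonise (6-exo-trig acyl substitution) to 18, while the mild aqueous acid cleaves the triethylsilyl ether selectively over the bulkier TBS ether without touching a stereocentre.

**Step 9**
Reactants: 19 (6S)-6-[(2R,6R)-6-(tert-butyldimethylsilyloxy)-2-hydroxy-4-oxopentadecyl]-5,6-dihydro-2H-pyran-2-one
Product: 20 (6S)-6-[(2S,4R,6R)-6-(tert-butyldimethylsilyloxy)-2,4-dihydroxypentadecyl]-5,6-dihydro-2H-pyran-2-one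
Conditions: Et2BOMe, THF/MeOH (4:1), −78 °C; NaBH4, −78 °C; AcOH; MeOH co-evaporation
Reagents that add atoms: none
Why: Narasaka–Prasad reduction, in which Et2BOMe forms a six-membered boron chelate between the free C2' hydroxyl and the ketone and external hydride attacks axially to give the 1,3-syn diol, so that C4' (4'R in 20 because of the silyl ether, 4'S in the target) is set by substrate control from C2', the chelate-activated ketone being expected to react ahead of the conjugated lactone at −78 °C.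

**Step 10**
Reactants: 20 (6S)-6-[(2S,4R,6R)-6-(tert-butyldimethylsilyloxy)-2,4-dihydroxypentadecyl]-5,6-dihydro-2H-pyran-2-one
Product: 21 (6S)-6-[(2S,4S,6R)-2,4,6-trihydroxypentadecyl]-5,6-dihydro-2H-pyran-2-one
Conditions: HF·pyridine, pyridine/THF, 0 °C → rt
Reagents that add atoms: none
Why: Fluoride-mediated cleavage of the secondary TBS ether under buffered HF·pyridine should leave the base-sensitive unsaturated lactone and the 1,3-diol array intact and touches no stereocentre.

**Compound list**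
1 | (R)-epichlorohydrin, (2R)-2-(chloromethyl)oxirane | ClC[C@H]1CO1 | starting material
2 | (2R)-1-chloroundecan-2-ol | ClC[C@H](O)CCCCCCCCC | intermediate
3 | (2R)-2-nonyloxirane, (R)-1,2-epoxyundecane | CCCCCCCCC[C@@H]1CO1 | intermediate
4 | 1,5-dichloropentane-2,4-dione | ClCC(=O)CC(=O)CCl | starting material
5 | (2R,4R)-1,5-dichloropentane-2,4-diol | ClC[C@H](O)C[C@@H](O)CCl | intermediate
6 | (2R,2'R)-2,2'-methylenebis(oxirane), (R,R)-1,2:4,5-diepoxypentane | C1O[C@@H]1C[C@@H]1CO1 | intermediate
7 | 2-(tert-butyldimethylsilyl)-1,3-dithiane | CC(C)(C)[Si](C)(C)C1SCCCS1 | starting material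
8 | 2-(tert-butyldimethylsilyl)-2-lithio-1,3-dithiane | [Li]C1([Si](C)(C)C(C)(C)C)SCCCS1 | intermediate
9 | lithium (2R)-1-[2-(tert-butyldimethylsilyl)-1,3-dithian-2-yl]undecan-2-olate | CCCCCCCCC[C@@H](O[Li])CC1([Si](C)(C)C(C)(C)C)SCCCS1 | intermediate
10 | 2-[(2R)-2-(tert-butyldimethylsilyloxy)undecyl]-2-lithio-1,3-dithiane | CCCCCCCCC[C@@H](O[Si](C)(C)C(C)(C)C)CC1([Li])SCCCS1 | intermediate
11 | lithium (2R)-1-{2-[(2R)-2-(tert-butyldimethylsilyloxy)undecyl]-1,3-dithian-2-yl}-3-[(2R)-oxiran-2-yl]propan-2-olate | CCCCCCCCC[C@@H](O[Si](C)(C)C(C)(C)C)CC1(C[C@H](O[Li])C[C@@H]2CO2)SCCCS1 | intermediate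
12 | 2-[(2R)-2-(tert-butyldimethylsilyloxy)undecyl]-2-{(2R)-3-[(2R)-oxiran-2-yl]-2-(triethylsilyloxy)propyl}-1,3-dithiane | CCCCCCCCC[C@@H](O[Si](C)(C)C(C)(C)C)CC1(C[C@H](O[Si](CC)(CC)CC)C[C@@H]2CO2)SCCCS1 | intermediate
13 | ethyl propiolate | C#CC(=O)OCC | starting material
14 | ethyl 3-lithioprop-2-ynoate | [Li]C#CC(=O)OCC | intermediate
15 | ethyl (5S,7R)-8-{2-[(2R)-2-(tert-butyldimethylsilyloxy)undecyl]-1,3-dithian-2-yl}-5-hydroxy-7-(triethylsilyloxy)oct-2-ynoate | CCCCCCCCC[C@@H](O[Si](C)(C)C(C)(C)C)CC1(C[C@H](O[Si](CC)(CC)CC)C[C@@H](O)CC#CC(=O)OCC)SCCCS1 | intermediate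
16 | ethyl (5S,7R,11R)-11-(tert-butyldimethylsilyloxy)-5-hydroxy-9-oxo-7-(triethylsilyloxy)icos-2-ynoate | CCCCCCCCC[C@@H](O[Si](C)(C)C(C)(C)C)CC(=O)C[C@H](O[Si](CC)(CC)CC)C[C@@H](O)CC#CC(=O)OCC | intermediate
17 | ethyl (2Z,5S,7R,11R)-11-(tert-butyldimethylsilyloxy)-5-hydroxy-9-oxo-7-(triethylsilyloxy)icos-2-enoate | CCCCCCCCC[C@@H](O[Si](C)(C)C(C)(C)C)CC(=O)C[C@H](O[Si](CC)(CC)CC)C[C@@H](O)C/C=C\C(=O)OCC | intermediate
18 | (6S)-6-[(2R,6R)-6-(tert-butyldimethylsilyloxy)-4-oxo-2-(triethylsilyloxy)pentadecyl]-5,6-dihydro-2H-pyran-2-one | CCCCCCCCC[C@@H](O[Si](C)(C)C(C)(C)C)CC(=O)C[C@H](O[Si](CC)(CC)CC)C[C@@H]1CC=CC(=O)O1 | intermediate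
19 | (6S)-6-[(2R,6R)-6-(tert-butyldimethylsilyloxy)-2-hydroxy-4-oxopentadecyl]-5,6-dihydro-2H-pyran-2-one | CCCCCCCCC[C@@H](O[Si](C)(C)C(C)(C)C)CC(=O)C[C@H](O)C[C@@H]1CC=CC(=O)O1 | intermediate
20 | (6S)-6-[(2S,4R,6R)-6-(tert-butyldimethylsilyloxy)-2,4-dihydroxypentadecyl]-5,6-dihydro-2H-pyran-2-one | CCCCCCCCC[C@@H](O[Si](C)(C)C(C)(C)C)C[C@H](O)C[C@H](O)C[C@@H]1CC=CC(=O)O1 | intermediate
21 | (6S)-6-[(2S,4S,6R)-2,4,6-trihydroxypentadecyl]-5,6-dihydro-2H-pyran-2-one | CCCCCCCCC[C@@H](O)C[C@H](O)C[C@H](O)C[C@@H]1CC=CC(=O)O1 | target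

**Step count:** 10 steps in total. Longest linear sequence: 8 steps (steps 3, 4, 5–10 from 4; equally steps 1, 2, 5–10 from 1).

**Steps most likely to fail**

Step 5. The carbanion released by the silyl shift may open the bis-oxirane a second time or be protonated before it alkylates, and the silyl migration may begin before HMPA is added, which would scramble the order of alkylation. Fallback, setting out from 3 and coming back at 10: 1,3-dithiane is lithiated (n-BuLi, THF, −30 °C) to 2-lithio-1,3-dithiane F1, which opens 3 at its CH2 to give (2R)-1-(1,3-dithian-2-yl)undecan-2-ol F2. Silylation (TBSCl, imidazole, DMF) should give tert-butyl{[(2R)-1-(1,3-dithian-2-yl)undecan-2-yl]oxy}dimethylsilane F3. Direct deprotonation of this compound (t-BuLi, THF/HMPA, −78 °C) gives carbanion 10 without any silyl migration, and 10 is taken on with 6 and TESCl as in step 5 to 12.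

Step 6. The lithiated propiolate decomposes above about −70 °C, so the opening may stall; a dithiane sulfur may also attack the BF3-activated oxirane, or the Lewis acid may ionise the triethylsilyl ether. Fallback, setting out from 12 and coming back at 18: CH2=CHMgBr with catalytic CuI (THF, −30 °C) opens the oxirane to (4S,6R)-7-{2-[(2R)-2-(tert-butyldimethylsilyloxy)undecyl]-1,3-dithian-2-yl}-6-(triethylsilyloxy)hept-1-en-4-ol F4. Acryloyl chloride and iPr2NEt (CH2Cl2, 0 °C) should give (4S,6R)-7-{2-[(2R)-2-(tert-butyldimethylsilyloxy)undecyl]-1,3-dithian-2-yl}-6-(triethylsilyloxy)hept-1-en-4-yl prop-2-enoate F5. MeI/CaCO3 (MeCN/H2O) unmasks the ketone to (4S,6R,10R)-10-(tert-butyldimethylsilyloxy)-8-oxo-6-(triethylsilyloxy)nonadec-1-en-4-yl prop-2-enoate F6. Ring-closing metathesis (second-generation Grubbs catalyst RuCl2(=CHPh)(PCy3)(H2IMes), CH2Cl2, 40 °C) closes the dihydropyranone to 18, which is isolated here and desilylated (TsOH·H2O, THF/H2O) to 19.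

Step 9. Hydride may add in conjugate fashion to the unsaturated lactone in competition with the chelate-directed ketone reduction, and incomplete chelate formation would erode facial control at C4'. Fallback, setting out from 16 and coming back at 20, which moves the directed reduction ahead of ring formation so that no lactone is present: AcOH/THF/H2O (rt) removes the triethylsilyl group to give ethyl (5S,7R,11R)-11-(tert-butyldimethylsilyloxy)-5,7-dihydroxy-9-oxoicos-2-ynoate F7. Et2BOMe/NaBH4 (THF/MeOH, −78 °C) should give the syn diol ethyl (5S,7R,9R,11R)-11-(tert-butyldimethylsilyloxy)-5,7,9-trihydroxyicos-2-ynoate F8. Semi-hydrogenation (H2, Pd/CaCO3 poisoned with Pb(OAc)2, quinoline, EtOAc) gives ethyl (2Z,5S,7R,9R,11R)-11-(tert-butyldimethylsilyloxy)-5,7,9-trihydroxyicos-2-enoate F9, which should lactonise through its 5-hydroxyl (catalytic TsOH·H2O, CH2Cl2) to 20.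

**Further compounds**
F1 | step 5 | 2-lithio-1,3-dithiane | [Li]C1SCCCS1
F2 | step 5 | (2R)-1-(1,3-dithian-2-yl)undecan-2-ol | CCCCCCCCC[C@@H](O)CC1SCCCS1
F3 | step 5 | tert-butyl{[(2R)-1-(1,3-dithian-2-yl)undecan-2-yl]oxy}dimethylsilane | CCCCCCCCC[C@@H](O[Si](C)(C)C(C)(C)C)CC1SCCCS1
F4 | step 6 | (4S,6R)-7-{2-[(2R)-2-(tert-butyldimethylsilyloxy)undecyl]-1,3-dithian-2-yl}-6-(triethylsilyloxy)hept-1-en-4-ol | CCCCCCCCC[C@@H](O[Si](C)(C)C(C)(C)C)CC1(C[C@H](O[Si](CC)(CC)CC)C[C@@H](O)CC=C)SCCCS1
F5 | step 6 | (4S,6R)-7-{2-[(2R)-2-(tert-butyldimethylsilyloxy)undecyl]-1,3-dithian-2-yl}-6-(triethylsilyloxy)hept-1-en-4-yl prop-2-enoate | CCCCCCCCC[C@@H](O[Si](C)(C)C(C)(C)C)CC1(C[C@H](O[Si](CC)(CC)CC)C[C@@H](OC(=O)C=C)CC=C)SCCCS1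
F6 | step 6 | (4S,6R,10R)-10-(tert-butyldimethylsilyloxy)-8-oxo-6-(triethylsilyloxy)nonadec-1-en-4-yl prop-2-enoate | CCCCCCCCC[C@@H](O[Si](C)(C)C(C)(C)C)CC(=O)C[C@H](O[Si](CC)(CC)CC)C[C@@H](OC(=O)C=C)CC=C
F7 | step 9 | ethyl (5S,7R,11R)-11-(tert-butyldimethylsilyloxy)-5,7-dihydroxy-9-oxoicos-2-ynoate | CCCCCCCCC[C@@H](O[Si](C)(C)C(C)(C)C)CC(=O)C[C@H](O)C[C@@H](O)CC#CC(=O)OCC
F8 | step 9 | ethyl (5S,7R,9R,11R)-11-(tert-butyldimethylsilyloxy)-5,7,9-trihydroxyicos-2-ynoate | CCCCCCCCC[C@@H](O[Si](C)(C)C(C)(C)C)C[C@H](O)C[C@H](O)C[C@@H](O)CC#CC(=O)OCC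
F9 | step 9 | ethyl (2Z,5S,7R,9R,11R)-11-(tert-butyldimethylsilyloxy)-5,7,9-trihydroxyicos-2-enoate | CCCCCCCCC[C@@H](O[Si](C)(C)C(C)(C)C)C[C@H](O)C[C@H](O)C[C@@H](O)C/C=C\C(=O)OCC
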